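**Plan**

Numbering: C1 (alkyne CH) to C15 (ethyl CH3); ring O–C7–C8–C9=C10–C11–C12–C13. Feature used: without its oxygen the oxocene is a cyclohept-4-enone (C13 = carbonyl carbon, C7 = α-carbon carrying C6, C9=C10 = the ring Z-alkene), so the ring oxygen can be inserted between C13 and C7 of a purchasable carbocycle.
Retrosynthesis: cut the acetate, then C2–C3 (Sonogashira) and C3=C4 (Takai), then C12–Br (from the inverted C12 alcohol), C13–H and C13=C14 (reduction of the ethylidene enol ether of a lactone) and C12–O (enolate hydroxylation), then O–C7/O–C13 (Baeyer–Villiger), finally C6–C7 (aldol).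
Forward: cyclohept-4-enone and a 3-silyloxypropanal are joined by an aldol reaction; the eight-membered ring arises by oxygen insertion into the carbocycle, not by cyclisation; the lactone is then converted into the 2,7,8-trisubstituted oxocene, and the enyne and the acetate come last.
Stereochemistry: C6 and C7 from the D-proline anti-aldol (C7 kept by retentive migration); C12 from face-selective enolate hydroxylation, then inverted on bromination; C13 from hydride addition to the ring oxocarbenium ion anti to C12–O; Z-C9=C10 from the starting ring; E-C3=C4 from the Takai olefination.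

Key step: step 5

Remark: D-proline, bis(trimethylsilyl) peroxide and the N-sulfonyloxaziridine are taken as purchasable reagents; TBS, TBDPS, TES and TMS stand for tert-butyldimethylsilyl, tert-butyldiphenylsilyl, triethylsilyl and trimethylsilyl; the target's atom numbers are used for all intermediates.

**Route**

Step 1
Reactants: 1 propane-1,3-diol
Product: 2 3-(TBDPSO)propan-1-ol
Conditions: TBDPSCl (1 equiv), imidazole, 1 (3 equiv), THF, 0 °C → rt
Reagents that add atoms: tert-butyl(chloro)diphenylsilane, CC(C)(C)[Si](Cl)(c1ccccc1)c1ccccc1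
Why: Statistical monosilylation (silyl ether formation) of the symmetrical diol used in excess should give the mono-TBDPS ether, a group chosen because it survives every acidic step up to its fluoride removal in step 12.

Step 2
Reactants: 2 3-(TBDPSO)propan-1-ol
Product: 3 3-(TBDPSO)propanal
Conditions: TEMPO (10 mol %), PhI(OAc)2 (1.1 equiv), CH2Cl2, rt
Reagents that add atoms: none
Why: TEMPO/PhI(OAc)2 oxidation takes the primary alcohol to the aldehyde without over-oxidation and under non-basic conditions that should not eliminate the β-silyloxy group.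

Step 3
Reactants: 3 3-(TBDPSO)propanal; 4 cyclohept-4-en-1-one
Product: 5 (2R)-2-[(1R)-1-hydroxy-3-(TBDPSO)propyl]cyclohept-4-en-1-one
Conditions: D-proline (30 mol %), 4 (4 equiv, excess recovered), DMF, 4 °C, slow addition of 3
Reagents that add atoms: none
Why: Proline-catalysed direct aldol reaction (enamine catalysis), in which the enamine of the symmetrical ketone, E by ring constraint, adds to the aldehyde through the carboxylic-acid-bridged chair transition state that gives the anti adduct and, with D-proline, the (7R,6R) pair (the mirror image of the L-proline series), while the single kind of α-carbon in the ketone removes any regiochemical question.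

Step 4
Reactants: 5 (2R)-2-[(1R)-1-hydroxy-3-(TBDPSO)propyl]cyclohept-4-en-1-one
Product: 6 (2R)-2-[(1R)-1-(TBSO)-3-(TBDPSO)propyl]cyclohept-4-en-1-one
Conditions: TBSOTf, 2,6-lutidine, CH2Cl2, −78 °C
Reagents that add atoms: tert-butyldimethylsilyl trifluoromethanesulfonate, CC(C)(C)[Si](C)(C)OS(=O)(=O)C(F)(F)F
Why: Silyl ether formation with the silyl triflate at low temperature should protect the hindered β-hydroxy ketone before retro-aldol cleavage or epimerisation at C7 can set in.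

Step 5
Reactants: 6 (2R)-2-[(1R)-1-(TBSO)-3-(TBDPSO)propyl]cyclohept-4-en-1-one
Product: 8 (5Z,8R)-8-[(1R)-1-(TBSO)-3-(TBDPSO)propyl]-3,4,7,8-tetrahydro-2H-oxocin-2-one, via bis-silyl Criegee adduct 7 (not isolated)
Conditions: Me3SiOOSiMe3 (2.5 equiv), TMSOTf (0.2 equiv), 4 Å MS, CH2Cl2, −40 → −20 °C
Reagents that add atoms: bis(trimethylsilyl) peroxide, C[Si](C)(C)OO[Si](C)(C)C
Why: The silyl peroxide, activated by TMSOTf, adds to the C13 carbonyl to give the Criegee adduct 7, in which the C13–C7 bond antiperiplanar to the O–O bond migrates to oxygen with loss of hexamethyldisiloxane, forming the O–C7 and O–C13 bonds. This is the Baeyer–Villiger oxidation in its bis(trimethylsilyl) peroxide/Lewis acid form, known for 2-substituted cycloalkanones and for ketones that carry alkenes. No ring is closed by cyclisation: the seven-membered carbocycle is enlarged to the eight-membered lactone by a 1,2-shift (ring expansion by oxygen insertion), so the Z geometry of C9=C10 is inherited from the carbocycle. No stereocentre is created, and C7 migrates with retention, so the (7R) centre of the aldol adduct becomes the ring-oxygen-bearing centre unchanged. Two selectivities are needed: migration of C7 over C12, secured by the higher migratory aptitude of the secondary carbon (lowered only slightly by the β-silyloxy group), and oxidation of the ketone over the alkene, secured by a peroxide that carries no electrophilic oxygen for epoxidation and reacts only through the carbonyl adduct.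

Step 6
Reactants: 8 (5Z,8R)-8-[(1R)-1-(TBSO)-3-(TBDPSO)propyl]-3,4,7,8-tetrahydro-2H-oxocin-2-one
Product: 10 (3R,5Z,8R)-3-hydroxy-8-[(1R)-1-(TBSO)-3-(TBDPSO)propyl]-3,4,7,8-tetrahydro-2H-oxocin-2-one, via potassium lactone enolate 9 (not isolated)
Conditions: KHMDS (1.2 equiv), THF, −78 °C; 2-(phenylsulfonyl)-3-phenyloxaziridine (1.5 equiv), −78 °C; AcOH quench
Reagents that add atoms: 2-(phenylsulfonyl)-3-phenyloxaziridine, O=S(=O)(N1OC1c1ccccc1)c1ccccc1
Why: Davis enolate hydroxylation, in which the potassium enolate 9 (potassium to avoid addition to the sulfonimine by-product) is oxidised on its exposed peripheral face, which in the conformer with the C7 side chain pseudo-equatorial is expected to place the new C12–O bond cis to that side chain (12R), the sense known for closely related eight-membered unsaturated lactone enolates and the one needed for the later inversion.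

Step 7
Reactants: 10 (3R,5Z,8R)-3-hydroxy-8-[(1R)-1-(TBSO)-3-(TBDPSO)propyl]-3,4,7,8-tetrahydro-2H-oxocin-2-one
Product: 11 (3R,5Z,8R)-8-[(1R)-1-(TBSO)-3-(TBDPSO)propyl]-3-(triethylsilyloxy)-3,4,7,8-tetrahydro-2H-oxocin-2-one
Conditions: TESCl, imidazole, DMF, 0 °C
Reagents that add atoms: chlorotriethylsilane, CC[Si](Cl)(CC)CC
Why: Silyl ether formation masks the C12 hydroxyl for the titanium chemistry with a group that mild acid later removes in the presence of the TBS and TBDPS ethers.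

Step 8
Reactants: 11 (3R,5Z,8R)-8-[(1R)-1-(TBSO)-3-(TBDPSO)propyl]-3-(triethylsilyloxy)-3,4,7,8-tetrahydro-2H-oxocin-2-one; 12 1,1-dibromoethane
Product: 13 (2Z,3R,5Z,8R)-2-ethylidene-8-[(1R)-1-(TBSO)-3-(TBDPSO)propyl]-3-(triethylsilyloxy)-3,4,7,8-tetrahydro-2H-oxocine
Conditions: TiCl4, TMEDA, Zn, PbCl2 (cat.), THF, 0 → 25 °C; aq K2CO3 work-up
Reagents that add atoms: none
Why: Takai–Utimoto alkylidenation of the ester carbonyl turns the lactone into the exocyclic ethylidene enol ether (C13=C14, C15) with the ring intact, avoiding the ring opening that an ethyl organometallic would cause with a medium-ring lactone, and the non-basic reagent should leave C12 unepimerised while the Z geometry it favours is erased in the next step.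

Step 9
Reactants: 13 (2Z,3R,5Z,8R)-2-ethylidene-8-[(1R)-1-(TBSO)-3-(TBDPSO)propyl]-3-(triethylsilyloxy)-3,4,7,8-tetrahydro-2H-oxocine
Product: 15 (2R,4Z,7R,8R)-8-ethyl-2-[(1R)-1-(TBSO)-3-(TBDPSO)propyl]-7-(triethylsilyloxy)-3,6,7,8-tetrahydro-2H-oxocine, via ring oxocarbenium trifluoroacetate 14 (not isolated)
Conditions: Et3SiH (5 equiv), TFA (3 equiv), CH2Cl2, −78 → −40 °C; NaHCO3 quench
Reagents that add atoms: none
Why: Ionic hydrogenation of the enol ether, in which protonation at C14 gives the ring oxocarbenium ion 14 and triethylsilane delivers hydride to C13 anti to the C12–O bond (polar Felkin–Anh approach, away from the triethylsilyloxy group), which is also the approach leading to the favoured 2,8-cis medium-ring ether, so that C13 should be set R with the ethyl group cis to both the C12 oxygen and the C7 side chain.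

Step 10
Reactants: 15 (2R,4Z,7R,8R)-8-ethyl-2-[(1R)-1-(TBSO)-3-(TBDPSO)propyl]-7-(triethylsilyloxy)-3,6,7,8-tetrahydro-2H-oxocine
Product: 16 (2R,3R,5Z,8R)-2-ethyl-8-[(1R)-1-(TBSO)-3-(TBDPSO)propyl]-3,4,7,8-tetrahydro-2H-oxocin-3-ol (the C12 alcohol)
Conditions: PPTS (cat.), MeOH/CH2Cl2, 0 °C
Reagents that add atoms: none
Why: Acid-catalysed methanolysis (selective silyl ether cleavage) removes the secondary triethylsilyl ether far faster than the secondary TBS or primary TBDPS ether, and any C12 alcohol already released by the acid of step 9 is the same product.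

Step 11
Reactants: 16 (2R,3R,5Z,8R)-2-ethyl-8-[(1R)-1-(TBSO)-3-(TBDPSO)propyl]-3,4,7,8-tetrahydro-2H-oxocin-3-ol
Product: 17 (2R,4Z,7S,8R)-7-bromo-8-ethyl-2-[(1R)-1-(TBSO)-3-(TBDPSO)propyl]-3,6,7,8-tetrahydro-2H-oxocine
Conditions: CBr4, (n-C8H17)3P, toluene, 70 °C
Reagents that add atoms: carbon tetrabromide, BrC(Br)(Br)Br
Why: Appel-type bromination converts the alcohol through its alkoxyphosphonium salt into the bromide by SN2 displacement with inversion, turning (12R)-OH into (12S)-Br trans to the ethyl group, a conversion that is well established for hydroxy-oxocenes of this kind.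

Step 12
Reactants: 17 (2R,4Z,7S,8R)-7-bromo-8-ethyl-2-[(1R)-1-(TBSO)-3-(TBDPSO)propyl]-3,6,7,8-tetrahydro-2H-oxocine
Product: 18 (3R)-3-[(2R,4Z,7S,8R)-7-bromo-8-ethyl-3,6,7,8-tetrahydro-2H-oxocin-2-yl]-3-(TBSO)propan-1-ol
Conditions: NH4F (excess), MeOH, 40 °C
Reagents that add atoms: none
Why: Fluoride-mediated silyl ether cleavage with ammonium fluoride in methanol is selective for the unhindered primary TBDPS ether over the hindered secondary TBS ether and is neither basic nor acidic enough to disturb the secondary bromide.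

Step 13
Reactants: 18 (3R)-3-[(2R,4Z,7S,8R)-7-bromo-8-ethyl-3,6,7,8-tetrahydro-2H-oxocin-2-yl]-3-(TBSO)propan-1-ol
Product: 19 (3R)-3-[(2R,4Z,7S,8R)-7-bromo-8-ethyl-3,6,7,8-tetrahydro-2H-oxocin-2-yl]-3-(TBSO)propanal
Conditions: Dess–Martin periodinane, pyridine, CH2Cl2, 0 °C → rt
Reagents that add atoms: none
Why: Dess–Martin oxidation gives the β-silyloxy aldehyde (C4) under buffered, non-basic conditions that should neither provoke β-elimination nor touch the bromide.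

Step 14
Reactants: 19 (3R)-3-[(2R,4Z,7S,8R)-7-bromo-8-ethyl-3,6,7,8-tetrahydro-2H-oxocin-2-yl]-3-(TBSO)propanal; 20 iodoform
Product: 21 (2R,4Z,7S,8R)-7-bromo-8-ethyl-2-[(1R,3E)-4-iodo-1-(TBSO)but-3-en-1-yl]-3,6,7,8-tetrahydro-2H-oxocine
Conditions: CrCl2 (6 equiv), CHI3 (2 equiv), THF/1,4-dioxane 1:6, 0 °C → rt
Reagents that add atoms: none
Why: Takai iodo-olefination converts the aldehyde into the (E)-vinyl iodide (C3=C4) through the gem-dichromium reagent and anti elimination from its adduct, E-selectively and under non-basic conditions compatible with the bromide and the silyl ether.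

Step 15
Reactants: 21 (2R,4Z,7S,8R)-7-bromo-8-ethyl-2-[(1R,3E)-4-iodo-1-(TBSO)but-3-en-1-yl]-3,6,7,8-tetrahydro-2H-oxocine; 22 ethynyltrimethylsilane
Product: 23 (2R,4Z,7S,8R)-7-bromo-8-ethyl-2-[(1R,3E)-1-(TBSO)-6-(trimethylsilyl)hex-3-en-5-yn-1-yl]-3,6,7,8-tetrahydro-2H-oxocine
Conditions: Pd(PPh3)4 (5 mol %), CuI (10 mol %), Et3N, THF, rt
Reagents that add atoms: none
Why: Sonogashira coupling of the (E)-vinyl iodide with the terminal alkyne proceeds at room temperature with retention of the alkene geometry, and the unactivated secondary alkyl bromide should not undergo oxidative addition under these conditions.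

Step 16
Reactants: 23 (2R,4Z,7S,8R)-7-bromo-8-ethyl-2-[(1R,3E)-1-(TBSO)-6-(trimethylsilyl)hex-3-en-5-yn-1-yl]-3,6,7,8-tetrahydro-2H-oxocine
Product: 24 (1R,3E)-1-[(2R,4Z,7S,8R)-7-bromo-8-ethyl-3,6,7,8-tetrahydro-2H-oxocin-2-yl]hex-3-en-5-yn-1-ol
Conditions: TBAF/AcOH (1:1, 3 equiv), THF, 0 °C → rt
Reagents that add atoms: none
Why: Fluoride-mediated desilylation removes the alkynyl trimethylsilyl group and the C6 TBS ether in one operation, the acetic acid buffer keeping the medium too weakly basic for elimination of HBr.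

Step 17
Reactants: 24 (1R,3E)-1-[(2R,4Z,7S,8R)-7-bromo-8-ethyl-3,6,7,8-tetrahydro-2H-oxocin-2-yl]hex-3-en-5-yn-1-ol
Product: 25 (1R,3E)-1-[(2R,4Z,7S,8R)-7-bromo-8-ethyl-3,6,7,8-tetrahydro-2H-oxocin-2-yl]hex-3-en-5-yn-1-yl acetate (CNP0278050.2)
Conditions: Ac2O, pyridine, DMAP (cat.), CH2Cl2, rt
Reagents that add atoms: acetic anhydride, CC(=O)OC(C)=O
Why: DMAP-catalysed acetylation (esterification) of the secondary C6 alcohol gives the acetate without affecting any stereocentre.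

**Compound list**

1 | propane-1,3-diol | OCCCO | starting material
2 | 3-(TBDPSO)propan-1-ol | CC(C)(C)[Si](OCCCO)(c1ccccc1)c1ccccc1 | intermediate
3 | 3-(TBDPSO)propanal | CC(C)(C)[Si](OCCC=O)(c1ccccc1)c1ccccc1 | intermediate
4 | cyclohept-4-en-1-one | O=C1CC/C=C\CC1 | starting material
5 | (2R)-2-[(1R)-1-hydroxy-3-(TBDPSO)propyl]cyclohept-4-en-1-one | CC(C)(C)[Si](c1ccccc1)(c1ccccc1)OCC[C@@H](O)[C@H]1C/C=C\CCC1=O | intermediate
6 | (2R)-2-[(1R)-1-(TBSO)-3-(TBDPSO)propyl]cyclohept-4-en-1-one | CC(C)(C)[Si](c1ccccc1)(c1ccccc1)OCC[C@@H](O[Si](C)(C)C(C)(C)C)[C@H]1C/C=C\CCC1=O | intermediate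
7 | bis-silyl Criegee adduct of 6: (2R)-2-[(1R)-1-(TBSO)-3-(TBDPSO)propyl]-1-(trimethylsilyloxy)-1-(trimethylsilylperoxy)cyclohept-4-ene, either configuration at C13 | CC(C)(C)[Si](c1ccccc1)(c1ccccc1)OCC[C@@H](O[Si](C)(C)C(C)(C)C)[C@H]1C/C=C\CCC1(O[Si](C)(C)C)OO[Si](C)(C)C | intermediate (not isolated)
8 | (5Z,8R)-8-[(1R)-1-(TBSO)-3-(TBDPSO)propyl]-3,4,7,8-tetrahydro-2H-oxocin-2-one | CC(C)(C)[Si](c1ccccc1)(c1ccccc1)OCC[C@@H](O[Si](C)(C)C(C)(C)C)[C@H]1C/C=C\CCC(=O)O1 | intermediate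
9 | potassium enolate of 8 (C12=C13–O⁻) | CC(C)(C)[Si](c1ccccc1)(c1ccccc1)OCC[C@@H](O[Si](C)(C)C(C)(C)C)[C@H]1C/C=C\C/C=C(/[O-])O1.[K+] | intermediate (not isolated)
10 | (3R,5Z,8R)-3-hydroxy-8-[(1R)-1-(TBSO)-3-(TBDPSO)propyl]-3,4,7,8-tetrahydro-2H-oxocin-2-one | CC(C)(C)[Si](c1ccccc1)(c1ccccc1)OCC[C@@H](O[Si](C)(C)C(C)(C)C)[C@H]1C/C=C\C[C@@H](O)C(=O)O1 | intermediate
11 | (3R,5Z,8R)-8-[(1R)-1-(TBSO)-3-(TBDPSO)propyl]-3-(triethylsilyloxy)-3,4,7,8-tetrahydro-2H-oxocin-2-one | CC(C)(C)[Si](c1ccccc1)(c1ccccc1)OCC[C@@H](O[Si](C)(C)C(C)(C)C)[C@H]1C/C=C\C[C@@H](O[Si](CC)(CC)CC)C(=O)O1 | intermediate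
12 | 1,1-dibromoethane | CC(Br)Br | starting material
13 | (2Z,3R,5Z,8R)-2-ethylidene-8-[(1R)-1-(TBSO)-3-(TBDPSO)propyl]-3-(triethylsilyloxy)-3,4,7,8-tetrahydro-2H-oxocine | CC(C)(C)[Si](c1ccccc1)(c1ccccc1)OCC[C@@H](O[Si](C)(C)C(C)(C)C)[C@H]1C/C=C\C[C@@H](O[Si](CC)(CC)CC)/C(=C/C)O1 | intermediate
14 | ring oxocarbenium trifluoroacetate from 13 (C13=O⁺, ethyl on C13) | CC(C)(C)[Si](c1ccccc1)(c1ccccc1)OCC[C@@H](O[Si](C)(C)C(C)(C)C)[C@H]1C/C=C\C[C@@H](O[Si](CC)(CC)CC)C(CC)=[O+]1.[O-]C(=O)C(F)(F)F | intermediate (not isolated)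
15 | (2R,4Z,7R,8R)-8-ethyl-2-[(1R)-1-(TBSO)-3-(TBDPSO)propyl]-7-(triethylsilyloxy)-3,6,7,8-tetrahydro-2H-oxocine | CC(C)(C)[Si](c1ccccc1)(c1ccccc1)OCC[C@@H](O[Si](C)(C)C(C)(C)C)[C@H]1C/C=C\C[C@@H](O[Si](CC)(CC)CC)[C@@H](CC)O1 | intermediate
16 | (2R,3R,5Z,8R)-2-ethyl-8-[(1R)-1-(TBSO)-3-(TBDPSO)propyl]-3,4,7,8-tetrahydro-2H-oxocin-3-ol | CC(C)(C)[Si](c1ccccc1)(c1ccccc1)OCC[C@@H](O[Si](C)(C)C(C)(C)C)[C@H]1C/C=C\C[C@@H](O)[C@@H](CC)O1 | intermediate
17 | (2R,4Z,7S,8R)-7-bromo-8-ethyl-2-[(1R)-1-(TBSO)-3-(TBDPSO)propyl]-3,6,7,8-tetrahydro-2H-oxocine | CC(C)(C)[Si](c1ccccc1)(c1ccccc1)OCC[C@@H](O[Si](C)(C)C(C)(C)C)[C@H]1C/C=C\C[C@H](Br)[C@@H](CC)O1 | intermediate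
18 | (3R)-3-[(2R,4Z,7S,8R)-7-bromo-8-ethyl-3,6,7,8-tetrahydro-2H-oxocin-2-yl]-3-(TBSO)propan-1-ol | OCC[C@@H](O[Si](C)(C)C(C)(C)C)[C@H]1C/C=C\C[C@H](Br)[C@@H](CC)O1 | intermediate
19 | (3R)-3-[(2R,4Z,7S,8R)-7-bromo-8-ethyl-3,6,7,8-tetrahydro-2H-oxocin-2-yl]-3-(TBSO)propanal | O=CC[C@@H](O[Si](C)(C)C(C)(C)C)[C@H]1C/C=C\C[C@H](Br)[C@@H](CC)O1 | intermediate
20 | iodoform | IC(I)I | starting material
21 | (2R,4Z,7S,8R)-7-bromo-8-ethyl-2-[(1R,3E)-4-iodo-1-(TBSO)but-3-en-1-yl]-3,6,7,8-tetrahydro-2H-oxocine | I/C=C/C[C@@H](O[Si](C)(C)C(C)(C)C)[C@H]1C/C=C\C[C@H](Br)[C@@H](CC)O1 | intermediate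
22 | ethynyltrimethylsilane | C#C[Si](C)(C)C | starting material
23 | (2R,4Z,7S,8R)-7-bromo-8-ethyl-2-[(1R,3E)-1-(TBSO)-6-(trimethylsilyl)hex-3-en-5-yn-1-yl]-3,6,7,8-tetrahydro-2H-oxocine | C[Si](C)(C)C#C/C=C/C[C@@H](O[Si](C)(C)C(C)(C)C)[C@H]1C/C=C\C[C@H](Br)[C@@H](CC)O1 | intermediate
24 | (1R,3E)-1-[(2R,4Z,7S,8R)-7-bromo-8-ethyl-3,6,7,8-tetrahydro-2H-oxocin-2-yl]hex-3-en-5-yn-1-ol | C#C/C=C/C[C@@H](O)[C@H]1C/C=C\C[C@H](Br)[C@@H](CC)O1 | intermediate
25 | (1R,3E)-1-[(2R,4Z,7S,8R)-7-bromo-8-ethyl-3,6,7,8-tetrahydro-2H-oxocin-2-yl]hex-3-en-5-yn-1-yl acetate | C#C/C=C/C[C@@H](OC(C)=O)[C@H]1C/C=C\C[C@H](Br)[C@@H](CC)O1 | target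

**Step count and risks**

Total step count: 17. Longest linear sequence: 17 steps (1 → 25; 4, 12, 20 and 22 enter along the way).

Steps most likely to fail:

Step 3 (aldol). The enamine of the seven-membered ketone may form slowly, the unbranched β-silyloxy aldehyde may self-condense or eliminate, and retro-aldol equilibration may erode the anti ratio. The fallback sets out from 3 and comes back at 6; it builds the C6/C7 pair in an open chain and closes the carbocycle afterwards. Aldehyde 3 is homologated with ethyl diazoacetate and catalytic SnCl2 (Roskamp reaction) to ethyl 3-oxo-5-(TBDPSO)pentanoate F1. Hydrogenation over RuCl2[(R)-BINAP] (Noyori) should give ethyl (3R)-3-hydroxy-5-(TBDPSO)pentanoate F2. Fráter–Seebach allylation of its dianion (LDA, 2.2 equiv; allyl bromide) should give, through the lithium chelate, the anti product ethyl (2R,3R)-3-hydroxy-2-(prop-2-en-1-yl)-5-(TBDPSO)pentanoate F3. Me(MeO)NH·HCl with i-PrMgCl converts it into the Weinreb amide (2R,3R)-3-hydroxy-N-methoxy-N-methyl-2-(prop-2-en-1-yl)-5-(TBDPSO)pentanamide F4, and TBSOTf/2,6-lutidine gives (2R,3R)-3-(TBSO)-N-methoxy-N-methyl-2-(prop-2-en-1-yl)-5-(TBDPSO)pentanamide F5. But-3-enylmagnesium bromide gives the dienone (6R,7R)-7-(TBSO)-9-(TBDPSO)-6-(prop-2-en-1-yl)non-1-en-5-one F6, and ring-closing metathesis with the second-generation Grubbs catalyst joins C9 to C10 and gives 6.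

Step 5 (Baeyer–Villiger). The C9=C10 alkene may be oxidised in competition, C12 may migrate instead of C7, and the Lewis acid may cause loss of the β-silyloxy group. The fallback sets out from 6 and comes back at 8; it takes the alkene out of play as its dibromide so that a conventional buffered peracid can be used. Pyridinium tribromide (CH2Cl2, −20 °C) adds bromine anti across C9=C10 to give (2R)-4,5-dibromo-2-[(1R)-1-(TBSO)-3-(TBDPSO)propyl]cycloheptan-1-one F7 (both trans-dibromides). Trifluoroperacetic acid buffered with Na2HPO4 (CH2Cl2, 0 °C) should give, by the same retentive migration of C7, (8R)-5,6-dibromo-8-[(1R)-1-(TBSO)-3-(TBDPSO)propyl]oxocan-2-one F8. Zinc dust in AcOH/Et2O removes the two bromine atoms by anti elimination, restores the Z-alkene and gives 8.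

Step 9 (reduction at C13). Hydride delivery may show poor facial selectivity, the oxocarbenium ion may be captured transannularly by the C9=C10 alkene, and the acid may remove silyl groups. The fallback sets out from 10 and comes back at 15; it sets C13 by intramolecular hydrosilylation from the C12 oxygen and so avoids cations. Alcohol 10 is silylated (TMSCl, Et3N) to (3R,5Z,8R)-8-[(1R)-1-(TBSO)-3-(TBDPSO)propyl]-3-(trimethylsilyloxy)-3,4,7,8-tetrahydro-2H-oxocin-2-one F9. Petasis methylenation (Cp2TiMe2, toluene, 65 °C) gives (3R,5Z,8R)-2-methylidene-8-[(1R)-1-(TBSO)-3-(TBDPSO)propyl]-3-(trimethylsilyloxy)-3,4,7,8-tetrahydro-2H-oxocine F10, and K2CO3/MeOH frees (3R,5Z,8R)-2-methylidene-8-[(1R)-1-(TBSO)-3-(TBDPSO)propyl]-3,4,7,8-tetrahydro-2H-oxocin-3-ol F11. (HMe2Si)2NH gives (3R,5Z,8R)-3-(dimethylsilyloxy)-2-methylidene-8-[(1R)-1-(TBSO)-3-(TBDPSO)propyl]-3,4,7,8-tetrahydro-2H-oxocine F12. Karstedt's platinum catalyst should close the cis-fused oxasilolane (C12–O–SiMe2–CH2–C13 ring on the oxocene, hydrogen at C13 anti to C12–O) F13. Tamao oxidation (H2O2, KF, KHCO3) gives (2R,3R,5Z,8R)-2-(hydroxymethyl)-8-[(1R)-1-(TBSO)-3-(TBDPSO)propyl]-3,4,7,8-tetrahydro-2H-oxocin-3-ol F14. Triflation of the primary alcohol followed in the same flask by silylation of the secondary one (Tf2O, 2,6-lutidine, −78 °C; then TESOTf) gives [(2R,3R,5Z,8R)-8-[(1R)-1-(TBSO)-3-(TBDPSO)propyl]-3-(triethylsilyloxy)-3,4,7,8-tetrahydro-2H-oxocin-2-yl]methyl trifluoromethanesulfonate F15. Me2CuLi displaces the triflate, completes the ethyl group and gives 15.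

**Further compounds**

F1 | step 3 | ethyl 3-oxo-5-(TBDPSO)pentanoate | CCOC(=O)CC(=O)CCO[Si](c1ccccc1)(c1ccccc1)C(C)(C)C
F2 | step 3 | ethyl (3R)-3-hydroxy-5-(TBDPSO)pentanoate | CCOC(=O)C[C@H](O)CCO[Si](c1ccccc1)(c1ccccc1)C(C)(C)C
F3 | step 3 | ethyl (2R,3R)-3-hydroxy-2-(prop-2-en-1-yl)-5-(TBDPSO)pentanoate | CCOC(=O)[C@H](CC=C)[C@H](O)CCO[Si](c1ccccc1)(c1ccccc1)C(C)(C)C
F4 | step 3 | (2R,3R)-3-hydroxy-N-methoxy-N-methyl-2-(prop-2-en-1-yl)-5-(TBDPSO)pentanamide | CON(C)C(=O)[C@H](CC=C)[C@H](O)CCO[Si](c1ccccc1)(c1ccccc1)C(C)(C)C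
F5 | step 3 | (2R,3R)-3-(TBSO)-N-methoxy-N-methyl-2-(prop-2-en-1-yl)-5-(TBDPSO)pentanamide | CON(C)C(=O)[C@H](CC=C)[C@H](O[Si](C)(C)C(C)(C)C)CCO[Si](c1ccccc1)(c1ccccc1)C(C)(C)C
F6 | step 3 | (6R,7R)-7-(TBSO)-9-(TBDPSO)-6-(prop-2-en-1-yl)non-1-en-5-one | C=CCCC(=O)[C@H](CC=C)[C@H](O[Si](C)(C)C(C)(C)C)CCO[Si](c1ccccc1)(c1ccccc1)C(C)(C)C
F7 | step 5 | (2R)-4,5-dibromo-2-[(1R)-1-(TBSO)-3-(TBDPSO)propyl]cycloheptan-1-one (4,5-trans, both anti-addition diastereomers) | CC(C)(C)[Si](c1ccccc1)(c1ccccc1)OCC[C@@H](O[Si](C)(C)C(C)(C)C)[C@H]1CC(Br)C(Br)CCC1=O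
F8 | step 5 | (8R)-5,6-dibromo-8-[(1R)-1-(TBSO)-3-(TBDPSO)propyl]oxocan-2-one (5,6-trans, both diastereomers) | CC(C)(C)[Si](c1ccccc1)(c1ccccc1)OCC[C@@H](O[Si](C)(C)C(C)(C)C)[C@H]1CC(Br)C(Br)CCC(=O)O1
F9 | step 9 | (3R,5Z,8R)-8-[(1R)-1-(TBSO)-3-(TBDPSO)propyl]-3-(trimethylsilyloxy)-3,4,7,8-tetrahydro-2H-oxocin-2-one | CC(C)(C)[Si](c1ccccc1)(c1ccccc1)OCC[C@@H](O[Si](C)(C)C(C)(C)C)[C@H]1C/C=C\C[C@@H](O[Si](C)(C)C)C(=O)O1
F10 | step 9 | (3R,5Z,8R)-2-methylidene-8-[(1R)-1-(TBSO)-3-(TBDPSO)propyl]-3-(trimethylsilyloxy)-3,4,7,8-tetrahydro-2H-oxocine | CC(C)(C)[Si](c1ccccc1)(c1ccccc1)OCC[C@@H](O[Si](C)(C)C(C)(C)C)[C@H]1C/C=C\C[C@@H](O[Si](C)(C)C)C(=C)O1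
F11 | step 9 | (3R,5Z,8R)-2-methylidene-8-[(1R)-1-(TBSO)-3-(TBDPSO)propyl]-3,4,7,8-tetrahydro-2H-oxocin-3-ol | CC(C)(C)[Si](c1ccccc1)(c1ccccc1)OCC[C@@H](O[Si](C)(C)C(C)(C)C)[C@H]1C/C=C\C[C@@H](O)C(=C)O1
F12 | step 9 | (3R,5Z,8R)-3-(dimethylsilyloxy)-2-methylidene-8-[(1R)-1-(TBSO)-3-(TBDPSO)propyl]-3,4,7,8-tetrahydro-2H-oxocine | CC(C)(C)[Si](c1ccccc1)(c1ccccc1)OCC[C@@H](O[Si](C)(C)C(C)(C)C)[C@H]1C/C=C\C[C@@H](O[SiH](C)C)C(=C)O1
F13 | step 9 | cis-fused oxasilolane (C12–O–SiMe2–CH2–C13 ring on the oxocene, hydrogen at C13 anti to C12–O) | CC(C)(C)[Si](c1ccccc1)(c1ccccc1)OCC[C@@H](O[Si](C)(C)C(C)(C)C)[C@H]1C/C=C\C[C@H]2O[Si](C)(C)C[C@H]2O1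
F14 | step 9 | (2R,3R,5Z,8R)-2-(hydroxymethyl)-8-[(1R)-1-(TBSO)-3-(TBDPSO)propyl]-3,4,7,8-tetrahydro-2H-oxocin-3-ol | CC(C)(C)[Si](c1ccccc1)(c1ccccc1)OCC[C@@H](O[Si](C)(C)C(C)(C)C)[C@H]1C/C=C\C[C@@H](O)[C@@H](CO)O1
F15 | step 9 | [(2R,3R,5Z,8R)-8-[(1R)-1-(TBSO)-3-(TBDPSO)propyl]-3-(triethylsilyloxy)-3,4,7,8-tetrahydro-2H-oxocin-2-yl]methyl trifluoromethanesulfonate | CC(C)(C)[Si](c1ccccc1)(c1ccccc1)OCC[C@@H](O[Si](C)(C)C(C)(C)C)[C@H]1C/C=C\C[C@@H](O[Si](CC)(CC)CC)[C@@H](COS(=O)(=O)C(F)(F)F)O1
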